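**Strategy.** The flavanone is cut between O1 and C2 and, on ring A, at both O1–C8a and C4a–C4. Ring A carries the ring oxygen on C8a and the carbonyl carbon on C4a as ortho neighbours, flanked by the C5 oxygen: exactly what a 3-alkoxyaryne accepts when it inserts into the C–O bond of a carboxylic acid. In one operation the aryne from a 4-geranyl-3,5-bis(methoxymethoxy)-2-silylphenyl triflate takes up an enantiopure (3R)-3-silyloxy-3-arylpropanoic acid, giving the complete C6–C3–C6 skeleton with a single free phenol and the 6-geranyl pattern fixed. Desilylation, Mitsunobu closure with inversion (3R to 2S) and acid removal of the methoxymethyl groups finish the synthesis.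

Key step: step 11

Remark: the benzylic oxygen travels as a TBS ether, because oxidative cleavage of a benzyl-type ether would endanger the geranyl CH2 para to the free phenol; methyl 3-hydroxy-4,5-dimethoxybenzoate is assumed purchasable; geranyl = (2E)-3,7-dimethylocta-2,6-dien-1-yl, MOM = methoxymethyl.

**Aryne precursor (ring A)**

Step 1
Reactants: 1 phloroglucinol
Product: 2 3,5-bis(methoxymethoxy)phenol
Conditions: MOMCl (2.1 equiv), i-Pr2NEt (2.5 equiv), DMF, 0 °C → rt; chromatography
Reagents that add atoms: chloromethyl methyl ether, COCCl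
Why: Base-mediated O-alkylation (Williamson-type) of the symmetric triol should give the bis-ether as the main statistical product, separable from the mono- and tris-ethers and free of regiochemical ambiguity.

Step 2
Reactants: 2 3,5-bis(methoxymethoxy)phenol
Product: 3 [3,5-bis(methoxymethoxy)phenoxy]tri(propan-2-yl)silane
Conditions: TIPSCl, imidazole, DMF, rt
Reagents that add atoms: chlorotri(propan-2-yl)silane, CC(C)[Si](Cl)(C(C)C)C(C)C
Why: Standard silylation of the remaining phenol installs a bulky, non-directing silyl ether that tolerates butyllithium and marks the oxygen that later becomes the triflate.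

Step 3
Reactants: 3 [3,5-bis(methoxymethoxy)phenoxy]tri(propan-2-yl)silane; 4 geranyl bromide
Product: 7 4-geranyl-3,5-bis(methoxymethoxy)phenol, via aryllithium 5 (not isolated), via geranylated silyl ether 6 (not isolated)
Conditions: n-BuLi (1.2 equiv), THF, 0 °C; CuBr·SMe2 (10 mol %), 4, −78 °C → rt; then TBAF (1.5 equiv), rt
Reagents that add atoms: none
Why: Directed ortho-metalation should occur at the carbon between the two cooperating MOM ethers, copper-catalysed SN2 allylation keeps the linear E-geranyl unit, and fluoride frees the phenol in the same flask.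

Step 4
Reactants: 7 4-geranyl-3,5-bis(methoxymethoxy)phenol
Product: 8 2-bromo-4-geranyl-3,5-bis(methoxymethoxy)phenol
Conditions: NBS (1.0 equiv), i-Pr2NH (10 mol %), CH2Cl2, −78 °C
Reagents that add atoms: N-bromosuccinimide, O=C1CCC(=O)N1Br
Why: Amine-catalysed ortho-bromination (electrophilic aromatic substitution) of the strongly activated ring, whose two free positions are equivalent, should be much faster at −78 °C than attack on the trisubstituted olefins, and one equivalent of reagent limits dibromination.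

Step 5
Reactants: 8 2-bromo-4-geranyl-3,5-bis(methoxymethoxy)phenol
Product: 11 4-geranyl-3,5-bis(methoxymethoxy)-2-(trimethylsilyl)phenyl trifluoromethanesulfonate, via TMS ether 9 (not isolated), via lithium silylphenolate 10 (not isolated)
Conditions: HMDS, THF, 65 °C, then concentrate; n-BuLi (1.1 equiv), THF, −78 °C; Tf2O (1.2 equiv), −78 → 0 °C
Reagents that add atoms: hexamethyldisilazane, C[Si](C)(C)N[Si](C)(C)C; trifluoromethanesulfonic anhydride, O=S(=O)(OS(=O)(=O)C(F)(F)F)C(F)(F)F
Why: O-silylation, fast bromine–lithium exchange, 1,3 O-to-C silyl shift (retro-Brook rearrangement) and O-triflation of the resulting phenolate form the standard one-pot entry to 2-silylaryl triflates.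

**Chiral acid (ring B)**

Step 6
Reactants: 12 methyl 3-hydroxy-4,5-dimethoxybenzoate
Product: 13 methyl 3,4-dimethoxy-5-(methoxymethoxy)benzoate
Conditions: MOMCl, i-Pr2NEt, CH2Cl2, 0 °C → rt
Reagents that add atoms: chloromethyl methyl ether, COCCl
Why: Routine MOM protection masks the ring B phenol against aryne O-arylation with a group that falls with the ring A ethers in the last step.

Step 7
Reactants: 13 methyl 3,4-dimethoxy-5-(methoxymethoxy)benzoate; 14 ethyl acetate
Product: 15 ethyl 3-[3,4-dimethoxy-5-(methoxymethoxy)phenyl]-3-oxopropanoate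
Conditions: LiN(SiMe3)2 (3 equiv), 14 (1.5 equiv), THF, −78 °C; then 13, −78 → 0 °C; aq. NH4Cl
Reagents that add atoms: none
Why: Crossed Claisen condensation of the lithium enolate of ethyl acetate with the non-enolisable benzoate is driven by deprotonation of the β-keto ester formed.

Step 8
Reactants: 15 ethyl 3-[3,4-dimethoxy-5-(methoxymethoxy)phenyl]-3-oxopropanoate
Product: 16 ethyl (3R)-3-hydroxy-3-[3,4-dimethoxy-5-(methoxymethoxy)phenyl]propanoate
Conditions: RuCl(p-cymene)[(R,R)-TsDPEN] (1 mol %), HCO2H/Et3N (5:2), 40 °C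
Reagents that add atoms: none
Why: Noyori asymmetric transfer hydrogenation of the aryl ketone, in which the (R,R)-ligand should direct hydride to the face that gives the (3R)-benzylic alcohol (the sense known for acetophenone-type ketones), under conditions that spare the aryl MOM ether.

Step 9
Reactants: 16 ethyl (3R)-3-hydroxy-3-[3,4-dimethoxy-5-(methoxymethoxy)phenyl]propanoate
Product: 17 ethyl (3R)-3-[(tert-butyldimethylsilyl)oxy]-3-[3,4-dimethoxy-5-(methoxymethoxy)phenyl]propanoate
Conditions: TBSCl, imidazole, DMF, rt → 40 °C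
Reagents that add atoms: tert-butylchlorodimethylsilane, CC(C)(C)[Si](C)(C)Cl
Why: Standard silylation under non-acidic conditions protects the carbinol without touching the stereocentre or the MOM ether.

Step 10
Reactants: 17 ethyl (3R)-3-[(tert-butyldimethylsilyl)oxy]-3-[3,4-dimethoxy-5-(methoxymethoxy)phenyl]propanoate
Product: 18 (3R)-3-[(tert-butyldimethylsilyl)oxy]-3-[3,4-dimethoxy-5-(methoxymethoxy)phenyl]propanoic acid
Conditions: LiOH·H2O, THF/MeOH/H2O, rt; then 1 M HCl to pH 4, 0 °C
Reagents that add atoms: lithium hydroxide (supplies the carboxyl OH oxygen), [Li+].[OH-]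
Why: Saponification at room temperature should leave the secondary TBS ether and the carbinol centre intact, since hydroxide does not enolise the ester enough for β-elimination.

**Key step and endgame**

Step 11
Reactants: 11 4-geranyl-3,5-bis(methoxymethoxy)-2-(trimethylsilyl)phenyl trifluoromethanesulfonate (1.3 equiv); 18 (3R)-3-[(tert-butyldimethylsilyl)oxy]-3-[3,4-dimethoxy-5-(methoxymethoxy)phenyl]propanoic acid
Product: 21 (3R)-3-[(tert-butyldimethylsilyl)oxy]-1-[3-geranyl-6-hydroxy-2,4-bis(methoxymethoxy)phenyl]-3-[3,4-dimethoxy-5-(methoxymethoxy)phenyl]propan-1-one, via aryne 19 (not isolated), via aryl anion 20 (not isolated)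
Conditions: CsF (4 equiv), THF, sealed tube, 110–125 °C
Reagents that add atoms: none
Why: Fluoride removes the trimethylsilyl group of 11 and expels triflate to give aryne 19; the carboxylate of 18 adds to the aryne carbon remote from the flanking MOM ether (future C8a), because that σ-withdrawing oxygen polarises the aryne so that the carbanion develops beside it (future C4a). Aryl anion 20 then attacks its own ester carbonyl through a four-membered transition state and the acyl C–O bond breaks, a net insertion of the aryne into the C–O bond of the acid that forms O1–C8a and C4a–C4. The closest known reaction is the fluoride-mediated union of carboxylic acids with 2-silylaryl triflates to give ortho-hydroxyaryl ketones, with the regiochemistry usual for nucleophiles adding to 3-alkoxyarynes. No ring is closed and no stereocentre is created; the carbinol centre of 18 is not involved and is carried through unchanged. The step needs regioselectivity across the aryne (secured by the alkoxy group beside C4a), acyl shift in preference to protonation of 20 (favoured by aprotic THF at high temperature) and survival of the β-silyloxy unit (helped by sparingly soluble, weakly basic CsF).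

Step 12
Reactants: 21 (3R)-3-[(tert-butyldimethylsilyl)oxy]-1-[3-geranyl-6-hydroxy-2,4-bis(methoxymethoxy)phenyl]-3-[3,4-dimethoxy-5-(methoxymethoxy)phenyl]propan-1-one
Product: 22 (3R)-1-[3-geranyl-6-hydroxy-2,4-bis(methoxymethoxy)phenyl]-3-hydroxy-3-[3,4-dimethoxy-5-(methoxymethoxy)phenyl]propan-1-one
Conditions: HF·pyridine, pyridine, THF, 0 °C → rt
Reagents that add atoms: none
Why: Buffered fluoride desilylation is non-oxidative and non-basic, so the geranyl chain, the aryl MOM ethers and the β-hydroxy ketone (no retro-aldol) should all survive.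

Step 13
Reactants: 22 (3R)-1-[3-geranyl-6-hydroxy-2,4-bis(methoxymethoxy)phenyl]-3-hydroxy-3-[3,4-dimethoxy-5-(methoxymethoxy)phenyl]propan-1-one
Product: 23 (2S)-6-geranyl-5,7-bis(methoxymethoxy)-2-[3,4-dimethoxy-5-(methoxymethoxy)phenyl]-2,3-dihydro-4H-chromen-4-one
Conditions: PPh3, DIAD, THF, 0 °C → rt
Reagents that add atoms: none
Why: Intramolecular Mitsunobu etherification, in which the only free phenol displaces the activated benzylic oxygen by SN2 with inversion (3R to 2S), the ring B aryl being too weakly donating to favour ionisation.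

Step 14
Reactants: 23 (2S)-6-geranyl-5,7-bis(methoxymethoxy)-2-[3,4-dimethoxy-5-(methoxymethoxy)phenyl]-2,3-dihydro-4H-chromen-4-one
Product: 24 (2S)-6-geranyl-5,7-dihydroxy-2-(3-hydroxy-4,5-dimethoxyphenyl)-2,3-dihydro-4H-chromen-4-one (CNP0228243.1)
Conditions: 3 M aq. HCl, MeOH, 40 °C
Reagents that add atoms: none
Why: Acid-catalysed acetal exchange removes the three aryl MOM ethers under conditions commonly used for prenylated flavanones, mild enough to leave the geranyl olefins and the C2 configuration untouched.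

**Compound list**

1 | phloroglucinol | Oc1cc(O)cc(O)c1 | starting material
2 | 3,5-bis(methoxymethoxy)phenol | COCOc1cc(O)cc(OCOC)c1 | intermediate
3 | [3,5-bis(methoxymethoxy)phenoxy]tri(propan-2-yl)silane | COCOc1cc(OCOC)cc(O[Si](C(C)C)(C(C)C)C(C)C)c1 | intermediate
4 | geranyl bromide, (2E)-1-bromo-3,7-dimethylocta-2,6-diene | BrC/C=C(\C)CCC=C(C)C | starting material
5 | {2,6-bis(methoxymethoxy)-4-[(triisopropylsilyl)oxy]phenyl}lithium | [Li]c1c(OCOC)cc(O[Si](C(C)C)(C(C)C)C(C)C)cc1OCOC | intermediate
6 | [4-geranyl-3,5-bis(methoxymethoxy)phenoxy]tri(propan-2-yl)silane | COCOc1cc(O[Si](C(C)C)(C(C)C)C(C)C)cc(OCOC)c1C/C=C(\C)CCC=C(C)C | intermediate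
7 | 4-geranyl-3,5-bis(methoxymethoxy)phenol | COCOc1cc(O)cc(OCOC)c1C/C=C(\C)CCC=C(C)C | intermediate
8 | 2-bromo-4-geranyl-3,5-bis(methoxymethoxy)phenol | Oc1cc(OCOC)c(C/C=C(\C)CCC=C(C)C)c(OCOC)c1Br | intermediate
9 | [2-bromo-4-geranyl-3,5-bis(methoxymethoxy)phenoxy]trimethylsilane | C[Si](C)(C)Oc1cc(OCOC)c(C/C=C(\C)CCC=C(C)C)c(OCOC)c1Br | intermediate
10 | lithium 4-geranyl-3,5-bis(methoxymethoxy)-2-(trimethylsilyl)phenolate | [Li+].[O-]c1cc(OCOC)c(C/C=C(\C)CCC=C(C)C)c(OCOC)c1[Si](C)(C)C | intermediate
11 | 4-geranyl-3,5-bis(methoxymethoxy)-2-(trimethylsilyl)phenyl trifluoromethanesulfonate | C[Si](C)(C)c1c(OS(=O)(=O)C(F)(F)F)cc(OCOC)c(C/C=C(\C)CCC=C(C)C)c1OCOC | intermediate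
12 | methyl 3-hydroxy-4,5-dimethoxybenzoate | COC(=O)c1cc(O)c(OC)c(OC)c1 | starting material
13 | methyl 3,4-dimethoxy-5-(methoxymethoxy)benzoate | COC(=O)c1cc(OC)c(OC)c(OCOC)c1 | intermediate
14 | ethyl acetate | CCOC(C)=O | starting material
15 | ethyl 3-[3,4-dimethoxy-5-(methoxymethoxy)phenyl]-3-oxopropanoate | CCOC(=O)CC(=O)c1cc(OC)c(OC)c(OCOC)c1 | intermediate
16 | ethyl (3R)-3-hydroxy-3-[3,4-dimethoxy-5-(methoxymethoxy)phenyl]propanoate | COc1cc([C@H](O)CC(=O)OCC)cc(OCOC)c1OC | intermediate
17 | ethyl (3R)-3-[(tert-butyldimethylsilyl)oxy]-3-[3,4-dimethoxy-5-(methoxymethoxy)phenyl]propanoate | COc1cc([C@H](O[Si](C)(C)C(C)(C)C)CC(=O)OCC)cc(OCOC)c1OC | intermediate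
18 | (3R)-3-[(tert-butyldimethylsilyl)oxy]-3-[3,4-dimethoxy-5-(methoxymethoxy)phenyl]propanoic acid | COc1cc([C@H](O[Si](C)(C)C(C)(C)C)CC(=O)O)cc(OCOC)c1OC | intermediate
19 | 4-geranyl-3,5-bis(methoxymethoxy)benzyne (1,2-didehydro) | COCOC1=CC#CC(OCOC)=C1C/C=C(\C)CCC=C(C)C | intermediate
20 | cesium 2-acyloxy-4-geranyl-3,5... aryl anion: the O-aryl ester of 18 carrying the carbanion between the ester oxygen and a MOM ether | [Cs+].COCOc1cc(OC(=O)C[C@@H](O[Si](C)(C)C(C)(C)C)c2cc(OC)c(OC)c(OCOC)c2)[c-]c(OCOC)c1C/C=C(\C)CCC=C(C)C | intermediate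
21 | (3R)-3-[(tert-butyldimethylsilyl)oxy]-1-[3-geranyl-6-hydroxy-2,4-bis(methoxymethoxy)phenyl]-3-[3,4-dimethoxy-5-(methoxymethoxy)phenyl]propan-1-one | COCOc1cc(O)c(C(=O)C[C@@H](O[Si](C)(C)C(C)(C)C)c2cc(OC)c(OC)c(OCOC)c2)c(OCOC)c1C/C=C(\C)CCC=C(C)C | intermediate
22 | (3R)-1-[3-geranyl-6-hydroxy-2,4-bis(methoxymethoxy)phenyl]-3-hydroxy-3-[3,4-dimethoxy-5-(methoxymethoxy)phenyl]propan-1-one | COCOc1cc(O)c(C(=O)C[C@@H](O)c2cc(OC)c(OC)c(OCOC)c2)c(OCOC)c1C/C=C(\C)CCC=C(C)C | intermediate
23 | (2S)-6-geranyl-5,7-bis(methoxymethoxy)-2-[3,4-dimethoxy-5-(methoxymethoxy)phenyl]-2,3-dihydro-4H-chromen-4-one | COc1cc([C@@H]2CC(=O)c3c(cc(OCOC)c(C/C=C(\C)CCC=C(C)C)c3OCOC)O2)cc(OCOC)c1OC | intermediate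
24 | (2S)-6-geranyl-5,7-dihydroxy-2-(3-hydroxy-4,5-dimethoxyphenyl)-2,3-dihydro-4H-chromen-4-one | COc1cc([C@@H]2CC(=O)c3c(cc(O)c(C/C=C(\C)CCC=C(C)C)c3O)O2)cc(O)c1OC | target

**Totals.** 14 steps in all; longest linear sequence 9 steps (steps 1–5 then 11–14, or steps 6–10 then 11–14).

**Steps most likely to fail**

1. Step 11. The aryl anion may be protonated before the acyl shift, giving the O-aryl ester. The product ketone may lose silanol by β-elimination and close to racemic flavanone. Bifluoride may strip the silyl ether at the temperature required. The fallback sets out from 8 and 18 and returns at 21. Acid 18 would be coupled with N,O-dimethylhydroxylamine (EDC·HCl, HOBt, i-Pr2NEt, CH2Cl2) to give the Weinreb amide (3R)-3-[(tert-butyldimethylsilyl)oxy]-N-methoxy-N-methyl-3-[3,4-dimethoxy-5-(methoxymethoxy)phenyl]propanamide F1. Bromophenol 8 would be deprotonated and exchanged with n-BuLi (2.1 equiv, THF, −78 °C) to lithium 4-geranyl-2-lithio-3,5-bis(methoxymethoxy)phenolate F2, whose C-acylation by F1 should give 21 after aqueous work-up.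

2. Step 13. Dehydration of the β-hydroxy ketone to the chalcone, or partial ionisation at the benzylic carbon, would erode the C2 configuration. The fallback sets out from 22 and returns at 23. KOH in EtOH at rt should convert 22 (Claisen–Schmidt-type dehydration) into the chalcone (E)-1-[3-geranyl-6-hydroxy-2,4-bis(methoxymethoxy)phenyl]-3-[3,4-dimethoxy-5-(methoxymethoxy)phenyl]prop-2-en-1-one F3. NaOAc in refluxing EtOH should then close it by oxa-Michael addition to racemic 6-geranyl-5,7-bis(methoxymethoxy)-2-[3,4-dimethoxy-5-(methoxymethoxy)phenyl]-2,3-dihydro-4H-chromen-4-one F4. Preparative HPLC on an amylose tris(3,5-dimethylphenylcarbamate) phase would deliver 23.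

3. Step 4. Electrophilic bromine may attack the geranyl olefins or brominate the ring twice. The fallback sets out from 7 and returns at 11, replacing steps 4 and 5 by carbamate-directed ortho-silylation. Phenol 7 with i-PrNCO and Et3N should give 4-geranyl-3,5-bis(methoxymethoxy)phenyl N-(propan-2-yl)carbamate F5. In-situ N-silylation (TBSOTf, TMEDA, Et2O), ortho-lithiation (n-BuLi, −78 °C) and Me3SiCl quench should give 4-geranyl-3,5-bis(methoxymethoxy)-2-(trimethylsilyl)phenyl N-(propan-2-yl)carbamate F6. Carbamate cleavage (Et2NH, DBU, MeCN, 40 °C) and trapping of the phenolate with PhNTf2 should give 11.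

**Further compounds**

F1 | step 11 | (3R)-3-[(tert-butyldimethylsilyl)oxy]-N-methoxy-N-methyl-3-[3,4-dimethoxy-5-(methoxymethoxy)phenyl]propanamide | COc1cc([C@H](O[Si](C)(C)C(C)(C)C)CC(=O)N(C)OC)cc(OCOC)c1OC
F2 | step 11 | lithium 4-geranyl-2-lithio-3,5-bis(methoxymethoxy)phenolate | [Li]Oc1cc(OCOC)c(C/C=C(\C)CCC=C(C)C)c(OCOC)c1[Li]
F3 | step 13 | (E)-1-[3-geranyl-6-hydroxy-2,4-bis(methoxymethoxy)phenyl]-3-[3,4-dimethoxy-5-(methoxymethoxy)phenyl]prop-2-en-1-one | COCOc1cc(O)c(C(=O)/C=C/c2cc(OC)c(OC)c(OCOC)c2)c(OCOC)c1C/C=C(\C)CCC=C(C)C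
F4 | step 13 | racemic 6-geranyl-5,7-bis(methoxymethoxy)-2-[3,4-dimethoxy-5-(methoxymethoxy)phenyl]-2,3-dihydro-4H-chromen-4-one | COc1cc(C2CC(=O)c3c(cc(OCOC)c(C/C=C(\C)CCC=C(C)C)c3OCOC)O2)cc(OCOC)c1OC
F5 | step 4 | 4-geranyl-3,5-bis(methoxymethoxy)phenyl N-(propan-2-yl)carbamate | CC(C)NC(=O)Oc1cc(OCOC)c(C/C=C(\C)CCC=C(C)C)c(OCOC)c1
F6 | step 4 | 4-geranyl-3,5-bis(methoxymethoxy)-2-(trimethylsilyl)phenyl N-(propan-2-yl)carbamate | CC(C)NC(=O)Oc1cc(OCOC)c(C/C=C(\C)CCC=C(C)C)c(OCOC)c1[Si](C)(C)C
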